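## The problem

Target 37 is a germacranolide of the melampolide type. A ten-membered carbocycle (C1–C10) is trans-fused at C6–C7 to an α-methylene-γ-butyrolactone (O6, C6, C7, C11, C12, exocyclic C13). The ring holds a Z (ring-cis) C1=C10 olefin bearing methyl C14 and a C4=C5 olefin whose hydroxymethyl C15 is cis to C6. O8 is esterified with (R)-3-hydroxy-2-methylpropanoic acid.

A medium ring with two trisubstituted olefins of opposite ring geometry cannot be closed at either olefin with reliable geometric control. Both olefins therefore have to be made in an open chain, and the ring closed through an sp3–sp3 bond.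

The ring carries three contiguous stereocentres: C6 (R), C7 (R) and C8 (S). Only C8, a plain secondary carbinol, can be installed on its own. It must control C7 and, through C7, C6. The side-chain centre is remote and can be bought.

Several groups will not survive rough treatment:
- The exo-methylene lactone is a Michael acceptor and is lost to amines, alkoxides, thiols and hydride.
- The 1,5-diene in the ten-membered ring invites transannular cyclisation under strong acid and Cope rearrangement on heating.
- The β-hydroxy ester side chain eliminates or migrates under base.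
- A free O8–H can translactonise onto C12.

The feature that makes the key step possible is the array O6–C6–C7–C11(=C13)–C12. It is the retron of the addition of a 2-(bromomethyl)acrylate to an aldehyde. Because C6–C7 belongs to both rings, forming that one bond closes the carbocycle and places O6 five atoms from the ester carbonyl, so the lactone follows.

## Retrosynthesis

**Side chain and silyl groups (37 ⇒ 36 ⇒ 30 + 34).** The two silyl ethers of 36 are removed last, and the O8–acyl bond is cut to give hydroxy lactone 30 and acid 34. The ester goes on late because a β-oxygenated ester would not survive the organometallic and oxidative steps before it. Acid 34 comes in two steps from hydroxy ester 31. The forward steps must acylate a hindered secondary alcohol without epimerising the acid, and desilylate under non-basic conditions. Alcohol 30 comes from lactone 29 by loss of the O8 triethylsilyl group, which is chosen to leave well before the two tert-butyldiphenylsilyl groups.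

**C6–C7 and O6–C12 (29 ⇒ 26).** Both bonds are cut together, giving the open-chain formyl allylic bromide 26. The neighbouring cuts are weaker: closing at C1=C10 or C4=C5 cannot control olefin geometry in a ten-membered ring, and closing at C2–C3 or C8–C9 builds no functionality. Only the C6–C7 cut uses the lactone as a retron, and its polarity (C6 electrophile, C7 nucleophile, C11 left unsaturated) matches the biosynthetic cyclisation. The precursor is acyclic with one stereocentre (C8). The forward reaction must give γ-attack, 1,2-addition, C6/C7 anti, C7 anti to O8, and no loss of the C8 oxygen. For that last point O8 carries a triethylsilyl ether. A benzyl-type ether could bridge to chromium and leave by vinylogous β-elimination; a bulky, poorly coordinating silyl ether does neither readily and strengthens the facial bias.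

**C7–C11 (26 ⇒ 25 ⇒ 24 ⇒ 22 ⇒ 20 + 21).** The (Z)-2-(bromomethyl)enoate of 24 is the allylic transposition product of Baylis–Hillman adduct 22. Cutting C7–C11 gives α-silyloxy aldehyde 20 and methyl acrylate 21. An olefination route would need a separate way to functionalise C13. C6 stays a 4-methoxybenzyl ether until the bromide is in place (24 → 25 → 26), because an enal would lose its geometry under the amine of the Baylis–Hillman step.

**C9–C10 and the C8 stereocentre (20 ⇒ 18 ⇒ 17 ⇒ 13 + 15).** Cutting C9–C10 gives alkenyl iodide 13 and epoxide 15, made in one step from (R)-glycidol 14. C8 is thus bought, not made. The alternative is asymmetric α-oxygenation of a C7 aldehyde, which needs an N–O cleavage and a diol differentiation on top. Here a bis-silylation (18) and a selective oxidation of the primary silyl ether give 20 directly. The forward step must open the epoxide at the terminal carbon with retention of olefin geometry.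

**C1=C10 (13 ⇒ 12).** The Z-iodoalkene is cut at the double bond, giving aldehyde 12 and an α-iodo ethylidene ylide. Nerol would supply this olefin ready-made and was weighed. It was set aside because the chain must then be extended at C2 through a stereodefined C15-oxygenated enal, the terminal olefin cleaved beside two others, and C8 oxygenated afterwards, which by count costs about three more steps in the longest line.

**C2–C3 and C4–C5 (12 ⇒ 10 ⇒ 8 ⇒ 7 ⇒ 5 + 4; 4 ⇒ 2 ⇒ 1).** Ester 10 is the Johnson–Claisen product of allylic alcohol 8. The rearrangement forms C2–C3 and sets C4=C5 with C6 cis to C15. Alcohol 8 comes from diol 7, which is the adduct (C4–C5) of lithiated 2-bromoprop-2-en-1-ol 5 and aldehyde 4. Aldehyde 4 comes from diol 1 via ether 2. A Wittig-type olefination of an α-silyloxy ketone would give poor geometric control at C4=C5; the sigmatropic route fixes it through a chair.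

## Roads not taken

**Alternative 1: enolate-triggered Grob fragmentation.** The cut is the transannular C5–C10 bond. Reconnecting it turns the ten-membered ring into cis-decalin mesylate A1, with a methyl ester at C4 and the mesylate at C1. In the forward step KN(SiMe3)2 would form the C4 ester enolate, which forms C4=C5, breaks C5–C10 and forms C1=C10 as the mesylate leaves, giving cyclodecadiene ester A2.
- Merits: no high dilution is needed. Both olefin geometries follow stereospecifically from the decalin: the cis fusion with an equatorial mesylate gives Z C1=C10, and the equatorial C6 bond gives the required C4=C5. C6–C8 are set on a cyclohexane. In geometric certainty this road is better than the chosen one.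
- Weak points: A1 needs seven stereocentres, four of which are destroyed. The exocyclic enolate must align with a ring bond, which a chair does not obviously allow, and elimination of the mesylate competes. A2 still lacks the lactone: C12 is at the alcohol level and C15 at the ester level, so several deprotection and redox steps must follow on a labile cyclodecadiene.
- Comparison: the chosen plan makes ring, lactone and methylene in one step from a chain at the right oxidation levels. Against the stereospecificity of the fragmentation it can set only substrate control.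

**Alternative 2: electroreductive nickel decarboxylative alkenylation.** The cut is C3–C4 in a preformed lactone. The precursor is redox-active ester A3, with an alkenyl iodide at C4 and an N-(acyloxy)phthalimide one carbon beyond C3. Under cathodic reduction with NiCl2·glyme and 2,2′-bipyridine, loss of CO2 would give the C3 radical, which is captured at nickel by the alkenyl iodide to give lactone A4.
- Merits: the new bond creates no stereocentre. C6, C7 and C8 are fixed beforehand on a γ-lactone by stepwise chemistry, so stereochemistry does not depend on the ring closure. This is better than the chosen plan. The conditions are neutral and tolerate silyl ethers.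
- Weak points: a free primary radical must close a strained ten-membered ring without a template, at a dilution where reduction and dimerisation of the radical compete. C13 has to be left out and added afterwards by α-methylenation, which would converge on 29. A3 needs a stereodefined trisubstituted alkenyl iodide and a separate lactone synthesis.
- Comparison: the length is equal or greater. The chosen plan has the better precedent for the ring size and builds the methylene in the same step; it concedes stereochemical security.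

**Alternative 3: Wittig–Still [2,3] ring contraction.** The cut is C7–C8. Reconnecting O8 to C13 gives thirteen-membered α-stannyl allyl ether A5. BuLi would exchange tin for lithium, and the α-alkoxy carbanion would attack C7, break O–C13 and contract the ring to cyclodecadienol A6.
- Merits: a thirteen-membered ether is easier to close than a ten-membered carbocycle, and the contraction needs no dilution. C7, C8 and the exocyclic methylene arise together. O8–H emerges free for acylation, which saves the deprotection the chosen plan needs.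
- Weak points: an enantioenriched α-alkoxystannane and stoichiometric tin are required. The facial course inside a thirteen-membered ring is not predictable from acyclic rules, and a [1,2]-shift competes. C12 is at the alcohol level, so deprotection and a two-level oxidation to the lactone must follow acylation, in the presence of the sensitive side chain.
- Comparison: several steps longer. The chosen plan delivers C12 as an ester and the lactone in the ring-forming step, but must accept a dilution-controlled closure.

Key step: step 16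

## Steps

Remark: germacrane numbering (C1–C15, O6, O8) is used for all intermediates. Alcohol 17 may contain its 1,2-silyl-shifted isomer, which step 10 converts to the same product 18. Adduct 22 is a mixture of C7 epimers that converge in step 13.

Step 1
Reactants: 1 (Z)-but-2-ene-1,4-diol
Product: 2 (Z)-1,4-bis[(4-methoxybenzyl)oxy]but-2-ene
Conditions: NaH, 4-methoxybenzyl chloride, Bu4NI (cat.), THF–DMF, 0 °C → rt
Reagents that add atoms: 4-methoxybenzyl chloride, COc1ccc(CCl)cc1
Why: Williamson etherification of both primary allylic hydroxyls; no stereocentre is involved.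

Step 2
Reactants: 2 (Z)-1,4-bis[(4-methoxybenzyl)oxy]but-2-ene
Product: 4 2-[(4-methoxybenzyl)oxy]acetaldehyde, via secondary ozonide 3 (not isolated)
Conditions: O3, CH2Cl2, −78 °C; PPh3, −78 °C → rt
Reagents that add atoms: ozone, [O-][O+]=O
Why: Ozonolysis with reductive work-up; the symmetrical olefin should give two equivalents of the same aldehyde, and the electron-rich benzyl ethers tolerate ozone at −78 °C when the reaction is stopped at the end point.

Step 3
Reactants: 5 2-bromoprop-2-en-1-ol; 4 2-[(4-methoxybenzyl)oxy]acetaldehyde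
Product: 7 rac-4-[(4-methoxybenzyl)oxy]-2-methylidenebutane-1,3-diol, via lithium 2-lithioprop-2-en-1-olate 6 (not isolated)
Conditions: t-BuLi (3 equiv), Et2O, −78 → 0 °C; then 4, −78 °C; aq. NH4Cl
Reagents that add atoms: none
Why: Deprotonation and bromine–lithium exchange give the O,C-dilithio reagent, which adds 1,2 to the aldehyde and forms C4–C5; the new carbinol is racemic, which is acceptable because step 5 destroys it.

Step 4
Reactants: 7 rac-4-[(4-methoxybenzyl)oxy]-2-methylidenebutane-1,3-diol
Product: 8 rac-3-{[tert-butyl(diphenyl)silyl]oxymethyl}-1-[(4-methoxybenzyl)oxy]but-3-en-2-ol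
Conditions: TBDPSCl (1.05 equiv), imidazole, CH2Cl2, −20 → 0 °C
Reagents that add atoms: tert-butyl(chloro)diphenylsilane, CC(C)(C)[Si](Cl)(c1ccccc1)c1ccccc1
Why: Selective silylation; the bulky chlorosilane should take the primary allylic hydroxyl (O15) and leave the secondary one free.

Step 5
Reactants: 8 rac-3-{[tert-butyl(diphenyl)silyl]oxymethyl}-1-[(4-methoxybenzyl)oxy]but-3-en-2-ol
Product: 10 ethyl (4Z)-4-{[tert-butyl(diphenyl)silyl]oxymethyl}-6-[(4-methoxybenzyl)oxy]hex-4-enoate, via ketene acetal 9 (not isolated)
Conditions: MeC(OEt)3, EtCO2H (cat.), xylene, 140 °C, EtOH distilled off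
Reagents that add atoms: triethyl orthoacetate, CCOC(C)(OCC)OCC
Why: Johnson–Claisen rearrangement forms C2–C3; in the chair transition state the C6 substituent is equatorial (the axial alternative meets a 1,3-diaxial clash with the ethoxy group), which should put C6 trans to the new chain and cis to C15 at C4=C5.

Step 6
Reactants: 10 ethyl (4Z)-4-{[tert-butyl(diphenyl)silyl]oxymethyl}-6-[(4-methoxybenzyl)oxy]hex-4-enoate
Product: 12 (4Z)-4-{[tert-butyl(diphenyl)silyl]oxymethyl}-6-[(4-methoxybenzyl)oxy]hex-4-enal, via aluminium hemiacetal 11 (not isolated)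
Conditions: i-Bu2AlH (1.1 equiv), CH2Cl2, −78 °C; MeOH, aq. potassium sodium tartrate
Reagents that add atoms: none
Why: Partial reduction of the ester; the tetrahedral aluminium hemiacetal is stable at −78 °C and releases the C1 aldehyde only on work-up.

Step 7
Reactants: 12 (4Z)-4-{[tert-butyl(diphenyl)silyl]oxymethyl}-6-[(4-methoxybenzyl)oxy]hex-4-enal
Product: 13 (2Z,6Z)-3-{[tert-butyl(diphenyl)silyl]oxymethyl}-7-iodo-1-[(4-methoxybenzyl)oxy]octa-2,6-diene
Conditions: EtPPh3I, n-BuLi, THF, 0 °C; I2, −78 °C; NaN(SiMe3)2, −78 → −20 °C; then 12, −78 °C → rt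
Reagents that add atoms: ethyltriphenylphosphonium iodide, CC[P+](c1ccccc1)(c1ccccc1)c1ccccc1.[I-]; iodine, II
Why: Stork–Zhao-type Wittig olefination with the α-iodo ethylidene ylide; kinetic cis-oxaphosphetane formation should place iodine cis to the chain, giving the Z-iodoalkene that maps onto Z C1=C10.

Step 8
Reactants: 14 (R)-glycidol
Product: 15 (S)-triethyl(oxiran-2-ylmethoxy)silane
Conditions: TESCl, Et3N, DMAP (cat.), CH2Cl2, 0 °C
Reagents that add atoms: chlorotriethylsilane, CC[Si](Cl)(CC)CC
Why: O-silylation; no bond at the stereocentre is touched, and the descriptor changes from R to S only through the priority rules.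

Step 9
Reactants: 13 (2Z,6Z)-3-{[tert-butyl(diphenyl)silyl]oxymethyl}-7-iodo-1-[(4-methoxybenzyl)oxy]octa-2,6-diene; 15 (S)-triethyl(oxiran-2-ylmethoxy)silane
Product: 17 (2S,4Z,8Z)-8-{[tert-butyl(diphenyl)silyl]oxymethyl}-10-[(4-methoxybenzyl)oxy]-4-methyl-1-(triethylsilyloxy)deca-4,8-dien-2-ol, via alkenyllithium 16 (not isolated)
Conditions: t-BuLi (2 equiv), Et2O, −78 °C; then 15, BF3·OEt2, −78 °C; aq. NaHCO3
Reagents that add atoms: none
Why: Iodine–lithium exchange keeps the olefin geometry, and the BF3-assisted SN2 opening at the unsubstituted epoxide carbon forms C9–C10; the C8 stereocentre comes unchanged from 15.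

Step 10
Reactants: 17 (2S,4Z,8Z)-8-{[tert-butyl(diphenyl)silyl]oxymethyl}-10-[(4-methoxybenzyl)oxy]-4-methyl-1-(triethylsilyloxy)deca-4,8-dien-2-ol
Product: 18 (2S,4Z,8Z)-8-{[tert-butyl(diphenyl)silyl]oxymethyl}-10-[(4-methoxybenzyl)oxy]-4-methyl-1,2-bis(triethylsilyloxy)deca-4,8-diene
Conditions: TESCl, imidazole, DMF, 0 °C
Reagents that add atoms: chlorotriethylsilane, CC[Si](Cl)(CC)CC
Why: Silylation of the remaining hydroxyl; any silyl-shifted isomer of 17 gives the same bis-silyl ether.

Step 11
Reactants: 18 (2S,4Z,8Z)-8-{[tert-butyl(diphenyl)silyl]oxymethyl}-10-[(4-methoxybenzyl)oxy]-4-methyl-1,2-bis(triethylsilyloxy)deca-4,8-diene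
Product: 20 (2S,4Z,8Z)-8-{[tert-butyl(diphenyl)silyl]oxymethyl}-10-[(4-methoxybenzyl)oxy]-4-methyl-2-(triethylsilyloxy)deca-4,8-dienal, via alkoxysulfonium chloride 19 (not isolated)
Conditions: (COCl)2, DMSO, CH2Cl2, −78 → −30 °C; Et3N, −78 → 0 °C
Reagents that add atoms: none
Why: Swern oxidation applied directly to a primary triethylsilyl ether: the activated sulfoxide attacks the less hindered silyl ether oxygen, chlorosilane leaves and the alkoxysulfonium salt collapses to the aldehyde, while the secondary silyl ether is too hindered to react.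

Step 12
Reactants: 20 (2S,4Z,8Z)-8-{[tert-butyl(diphenyl)silyl]oxymethyl}-10-[(4-methoxybenzyl)oxy]-4-methyl-2-(triethylsilyloxy)deca-4,8-dienal; 21 methyl acrylate
Product: 22 methyl (4S,6Z,10Z)-10-{[tert-butyl(diphenyl)silyl]oxymethyl}-3-hydroxy-12-[(4-methoxybenzyl)oxy]-6-methyl-2-methylidene-4-(triethylsilyloxy)dodeca-6,10-dienoate (both C3 epimers)
Conditions: DABCO (1 equiv), methyl acrylate (excess), 1,4-dioxane–H2O (3:1), rt
Reagents that add atoms: none
Why: Morita–Baylis–Hillman reaction forms C7–C11 on an aldehyde activated by its α-oxygen; the C7 carbinol need not be controlled because step 13 turns it into an sp2 carbon.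

Step 13
Reactants: 22 methyl (4S,6Z,10Z)-10-{[tert-butyl(diphenyl)silyl]oxymethyl}-3-hydroxy-12-[(4-methoxybenzyl)oxy]-6-methyl-2-methylidene-4-(triethylsilyloxy)dodeca-6,10-dienoate
Product: 24 methyl (2Z,4S,6Z,10Z)-2-(bromomethyl)-10-{[tert-butyl(diphenyl)silyl]oxymethyl}-12-[(4-methoxybenzyl)oxy]-6-methyl-4-(triethylsilyloxy)dodeca-2,6,10-trienoate, via alkoxysulfonium bromide 23 (not isolated)
Conditions: NBS, Me2S, CH2Cl2, 0 °C; then 22, 0 °C → rt
Reagents that add atoms: N-bromosuccinimide, O=C1CCC(=O)N1Br
Why: Corey–Kim-type activation of the allylic alcohol followed by SN2′ attack of bromide at C13; Baylis–Hillman alcohols are known to give the (Z)-2-(bromomethyl)alk-2-enoate, with C8 trans to the ester, as the favoured isomer.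

Step 14
Reactants: 24 methyl (2Z,4S,6Z,10Z)-2-(bromomethyl)-10-{[tert-butyl(diphenyl)silyl]oxymethyl}-12-[(4-methoxybenzyl)oxy]-6-methyl-4-(triethylsilyloxy)dodeca-2,6,10-trienoate
Product: 25 methyl (2Z,4S,6Z,10Z)-2-(bromomethyl)-10-{[tert-butyl(diphenyl)silyl]oxymethyl}-12-hydroxy-6-methyl-4-(triethylsilyloxy)dodeca-2,6,10-trienoate
Conditions: DDQ, CH2Cl2–pH 7 buffer (10:1), 0 °C
Reagents that add atoms: none
Why: Oxidative cleavage of the 4-methoxybenzyl ether; the buffered, neutral medium should leave the silyl ethers and the allylic bromide alone.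

Step 15
Reactants: 25 methyl (2Z,4S,6Z,10Z)-2-(bromomethyl)-10-{[tert-butyl(diphenyl)silyl]oxymethyl}-12-hydroxy-6-methyl-4-(triethylsilyloxy)dodeca-2,6,10-trienoate
Product: 26 methyl (2Z,4S,6Z,10Z)-2-(bromomethyl)-10-{[tert-butyl(diphenyl)silyl]oxymethyl}-6-methyl-12-oxo-4-(triethylsilyloxy)dodeca-2,6,10-trienoate
Conditions: MnO2 (activated, excess), CH2Cl2, rt, dark
Reagents that add atoms: none
Why: Chemoselective oxidation of the primary allylic alcohol with manganese dioxide; the neutral heterogeneous oxidant should keep the geometry of the C4=C5 enal and spare the bromide.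

Step 16
Reactants: 26 methyl (2Z,4S,6Z,10Z)-2-(bromomethyl)-10-{[tert-butyl(diphenyl)silyl]oxymethyl}-6-methyl-12-oxo-4-(triethylsilyloxy)dodeca-2,6,10-trienoate
Product: 29 (3aS,4S,6Z,10Z,11aR)-10-{[tert-butyl(diphenyl)silyl]oxymethyl}-6-methyl-3-methylidene-4-(triethylsilyloxy)-3a,4,5,8,9,11a-hexahydrocyclodeca[b]furan-2(3H)-one, via allylchromium dichloride 27 (not isolated), via chromium alkoxide 28 (not isolated)
Conditions: CrCl2 (8 equiv), THF–DMF (4:1), slow addition of 26 (final 0.003 M), rt; then 45 °C; aq. NH4Cl
Reagents that add atoms: none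
Why: Two equivalents of CrCl2 (divalent chromium) reduce the C13–Br bond to allylchromium 27 (trivalent chromium), which adds through its γ-carbon C7 to the C6 aldehyde in a closed six-membered chair transition state, forming C6–C7 and the ten-membered ring; chromium alkoxide 28 then attacks the C12 methyl ester and expels methoxide. The closest known reaction type is the intramolecular Nozaki–Hiyama allylation of formyl 2-(bromomethyl)acrylates, which is established for ten-membered α-methylene lactones of the germacranolide class. The carbocycle closes end to end by exo attack on the aldehyde carbon (10-exo-trig), the lactone by 5-exo-trig acyl substitution. C6/C7 anti (trans lactone) should follow from the chair in which C5 and C8 are both equatorial, a geometry the allylchromium can reach because its σ- and π-bonded forms interconvert; the Z C1=C10 olefin and the C4=C5 enal act as turn elements that bring the termini together. C7 is set relative to C8 by allylic 1,3-strain: H8 lies in the plane of the C7=C11 bond, the triethylsilyloxy group covers one face and the tether leaving from C9 delivers C6 to the other, which puts C11 anti to O8 as in 37. The step needs 1,2- over 1,4-addition and γ- over α-attack (both inherent to allylchromium reagents), ring closure over oligomerisation (slow addition at high dilution) and retention of the C8 oxygen, for which a bulky, poorly coordinating silyl ether was chosen over a benzyl-type ether or the ester itself.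

Step 17
Reactants: 29 (3aS,4S,6Z,10Z,11aR)-10-{[tert-butyl(diphenyl)silyl]oxymethyl}-6-methyl-3-methylidene-4-(triethylsilyloxy)-3a,4,5,8,9,11a-hexahydrocyclodeca[b]furan-2(3H)-one
Product: 30 (3aR,4S,6Z,10Z,11aR)-10-{[tert-butyl(diphenyl)silyl]oxymethyl}-4-hydroxy-6-methyl-3-methylidene-3a,4,5,8,9,11a-hexahydrocyclodeca[b]furan-2(3H)-one
Conditions: PPTS (cat.), MeOH–CH2Cl2, 0 °C → rt
Reagents that add atoms: none
Why: Acid-catalysed methanolysis; the secondary triethylsilyl ether is far more labile than the primary tert-butyldiphenylsilyl ether, and the mild acid should neither add methanol to the methylene lactone nor move the lactone to O8.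

Step 18
Reactants: 31 methyl (R)-3-hydroxy-2-methylpropanoate
Product: 32 methyl (R)-3-{[tert-butyl(diphenyl)silyl]oxy}-2-methylpropanoate
Conditions: TBDPSCl, imidazole, DMF, 0 °C → rt
Reagents that add atoms: tert-butyl(chloro)diphenylsilane, CC(C)(C)[Si](Cl)(c1ccccc1)c1ccccc1
Why: Silylation of the primary hydroxyl; the stereocentre is not involved.

Step 19
Reactants: 32 methyl (R)-3-{[tert-butyl(diphenyl)silyl]oxy}-2-methylpropanoate
Product: 34 (R)-3-{[tert-butyl(diphenyl)silyl]oxy}-2-methylpropanoic acid, via lithium carboxylate 33 (not isolated)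
Conditions: LiOH·H2O, THF–MeOH–H2O, 0 °C; then 1 M HCl to pH 3
Reagents that add atoms: lithium hydroxide, [Li+].[OH-]
Why: Saponification at low temperature; the carboxylate formed is not prone to α-deprotonation, so the R configuration should be kept.

Step 20
Reactants: 30 (3aR,4S,6Z,10Z,11aR)-10-{[tert-butyl(diphenyl)silyl]oxymethyl}-4-hydroxy-6-methyl-3-methylidene-3a,4,5,8,9,11a-hexahydrocyclodeca[b]furan-2(3H)-one; 34 (R)-3-{[tert-butyl(diphenyl)silyl]oxy}-2-methylpropanoic acid
Product: 36 (3aR,4S,6Z,10Z,11aR)-10-{[tert-butyl(diphenyl)silyl]oxymethyl}-6-methyl-3-methylidene-2-oxo-2,3,3a,4,5,8,9,11a-octahydrocyclodeca[b]furan-4-yl (2R)-3-{[tert-butyl(diphenyl)silyl]oxy}-2-methylpropanoate, via O-acylisourea 35 (not isolated)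
Conditions: DCC, DMAP (cat.), CH2Cl2, 0 °C → rt
Reagents that add atoms: none
Why: Steglich esterification of the only free hydroxyl; sub-stoichiometric DMAP at low temperature should transfer the acyl group without epimerising its α-carbon and without moving the lactone.

Step 21
Reactants: 36 (3aR,4S,6Z,10Z,11aR)-10-{[tert-butyl(diphenyl)silyl]oxymethyl}-6-methyl-3-methylidene-2-oxo-2,3,3a,4,5,8,9,11a-octahydrocyclodeca[b]furan-4-yl (2R)-3-{[tert-butyl(diphenyl)silyl]oxy}-2-methylpropanoate
Product: 37 (3aR,4S,6Z,10Z,11aR)-10-(hydroxymethyl)-6-methyl-3-methylidene-2-oxo-2,3,3a,4,5,8,9,11a-octahydrocyclodeca[b]furan-4-yl (2R)-3-hydroxy-2-methylpropanoate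
Conditions: HF·pyridine, pyridine, THF, 0 °C → rt
Reagents that add atoms: none
Why: Fluoride-mediated cleavage of both silyl ethers under buffered, non-basic conditions, which should avoid acyl migration, β-elimination in the side chain and conjugate addition to the methylene lactone.

## Compound list

1 | (Z)-but-2-ene-1,4-diol | OC/C=C\CO | starting material
2 | (Z)-1,4-bis[(4-methoxybenzyl)oxy]but-2-ene | COc1ccc(COC/C=C\COCc2ccc(OC)cc2)cc1 | intermediate
3 | 3,5-bis{[(4-methoxybenzyl)oxy]methyl}-1,2,4-trioxolane (secondary ozonide, not isolated) | COc1ccc(COCC2OOC(COCc3ccc(OC)cc3)O2)cc1 | intermediate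
4 | 2-[(4-methoxybenzyl)oxy]acetaldehyde | O=CCOCc1ccc(OC)cc1 | intermediate
5 | 2-bromoprop-2-en-1-ol | OCC(Br)=C | starting material
6 | lithium 2-lithioprop-2-en-1-olate (not isolated) | [Li]OCC([Li])=C | intermediate
7 | rac-4-[(4-methoxybenzyl)oxy]-2-methylidenebutane-1,3-diol | OCC(=C)C(O)COCc1ccc(OC)cc1 | intermediate
8 | rac-3-{[tert-butyl(diphenyl)silyl]oxymethyl}-1-[(4-methoxybenzyl)oxy]but-3-en-2-ol | C=C(CO[Si](c1ccccc1)(c1ccccc1)C(C)(C)C)C(O)COCc1ccc(OC)cc1 | intermediate
9 | 1-ethoxyethenyl ether of 8 (ketene acetal, not isolated) | C=C(OCC)OC(COCc1ccc(OC)cc1)C(=C)CO[Si](c1ccccc1)(c1ccccc1)C(C)(C)C | intermediate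
10 | ethyl (4Z)-4-{[tert-butyl(diphenyl)silyl]oxymethyl}-6-[(4-methoxybenzyl)oxy]hex-4-enoate | COc1ccc(COC/C=C(\CO[Si](c2ccccc2)(c2ccccc2)C(C)(C)C)CCC(=O)OCC)cc1 | intermediate
11 | diisobutylaluminium hemiacetal of 10 (not isolated) | COc1ccc(COC/C=C(\CO[Si](c2ccccc2)(c2ccccc2)C(C)(C)C)CCC(OCC)O[Al](CC(C)C)CC(C)C)cc1 | intermediate
12 | (4Z)-4-{[tert-butyl(diphenyl)silyl]oxymethyl}-6-[(4-methoxybenzyl)oxy]hex-4-enal | COc1ccc(COC/C=C(\CO[Si](c2ccccc2)(c2ccccc2)C(C)(C)C)CCC=O)cc1 | intermediate
13 | (2Z,6Z)-3-{[tert-butyl(diphenyl)silyl]oxymethyl}-7-iodo-1-[(4-methoxybenzyl)oxy]octa-2,6-diene | COc1ccc(COC/C=C(\CO[Si](c2ccccc2)(c2ccccc2)C(C)(C)C)CC/C=C(/C)I)cc1 | intermediate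
14 | (R)-glycidol [(R)-oxiran-2-ylmethanol] | OC[C@@H]1CO1 | starting material
15 | (S)-triethyl(oxiran-2-ylmethoxy)silane | CC[Si](CC)(CC)OC[C@@H]1CO1 | intermediate
16 | alkenyllithium from 13 (lithium in place of iodine, geometry retained; not isolated) | COc1ccc(COC/C=C(\CO[Si](c2ccccc2)(c2ccccc2)C(C)(C)C)CC/C=C(/C)[Li])cc1 | intermediate
17 | (2S,4Z,8Z)-8-{[tert-butyl(diphenyl)silyl]oxymethyl}-10-[(4-methoxybenzyl)oxy]-4-methyl-1-(triethylsilyloxy)deca-4,8-dien-2-ol | COc1ccc(COC/C=C(\CO[Si](c2ccccc2)(c2ccccc2)C(C)(C)C)CC/C=C(/C)C[C@H](O)CO[Si](CC)(CC)CC)cc1 | intermediate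
18 | (2S,4Z,8Z)-8-{[tert-butyl(diphenyl)silyl]oxymethyl}-10-[(4-methoxybenzyl)oxy]-4-methyl-1,2-bis(triethylsilyloxy)deca-4,8-diene | COc1ccc(COC/C=C(\CO[Si](c2ccccc2)(c2ccccc2)C(C)(C)C)CC/C=C(/C)C[C@H](O[Si](CC)(CC)CC)CO[Si](CC)(CC)CC)cc1 | intermediate
19 | C7 alkoxy(dimethyl)sulfonium chloride from 18 (not isolated) | COc1ccc(COC/C=C(\CO[Si](c2ccccc2)(c2ccccc2)C(C)(C)C)CC/C=C(/C)C[C@H](O[Si](CC)(CC)CC)CO[S+](C)C)cc1.[Cl-] | intermediate
20 | (2S,4Z,8Z)-8-{[tert-butyl(diphenyl)silyl]oxymethyl}-10-[(4-methoxybenzyl)oxy]-4-methyl-2-(triethylsilyloxy)deca-4,8-dienal | COc1ccc(COC/C=C(\CO[Si](c2ccccc2)(c2ccccc2)C(C)(C)C)CC/C=C(/C)C[C@H](O[Si](CC)(CC)CC)C=O)cc1 | intermediate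
21 | methyl acrylate | C=CC(=O)OC | starting material
22 | methyl (4S,6Z,10Z)-10-{[tert-butyl(diphenyl)silyl]oxymethyl}-3-hydroxy-12-[(4-methoxybenzyl)oxy]-6-methyl-2-methylidene-4-(triethylsilyloxy)dodeca-6,10-dienoate (both C3 epimers) | COc1ccc(COC/C=C(\CO[Si](c2ccccc2)(c2ccccc2)C(C)(C)C)CC/C=C(/C)C[C@H](O[Si](CC)(CC)CC)C(O)C(=C)C(=O)OC)cc1 | intermediate
23 | C7 alkoxy(dimethyl)sulfonium bromide from 22 (not isolated) | COc1ccc(COC/C=C(\CO[Si](c2ccccc2)(c2ccccc2)C(C)(C)C)CC/C=C(/C)C[C@H](O[Si](CC)(CC)CC)C(O[S+](C)C)C(=C)C(=O)OC)cc1.[Br-] | intermediate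
24 | methyl (2Z,4S,6Z,10Z)-2-(bromomethyl)-10-{[tert-butyl(diphenyl)silyl]oxymethyl}-12-[(4-methoxybenzyl)oxy]-6-methyl-4-(triethylsilyloxy)dodeca-2,6,10-trienoate | COc1ccc(COC/C=C(\CO[Si](c2ccccc2)(c2ccccc2)C(C)(C)C)CC/C=C(/C)C[C@H](O[Si](CC)(CC)CC)/C=C(\CBr)C(=O)OC)cc1 | intermediate
25 | methyl (2Z,4S,6Z,10Z)-2-(bromomethyl)-10-{[tert-butyl(diphenyl)silyl]oxymethyl}-12-hydroxy-6-methyl-4-(triethylsilyloxy)dodeca-2,6,10-trienoate | OC/C=C(\CO[Si](c1ccccc1)(c1ccccc1)C(C)(C)C)CC/C=C(/C)C[C@H](O[Si](CC)(CC)CC)/C=C(\CBr)C(=O)OC | intermediate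
26 | methyl (2Z,4S,6Z,10Z)-2-(bromomethyl)-10-{[tert-butyl(diphenyl)silyl]oxymethyl}-6-methyl-12-oxo-4-(triethylsilyloxy)dodeca-2,6,10-trienoate | O=C/C=C(\CO[Si](c1ccccc1)(c1ccccc1)C(C)(C)C)CC/C=C(/C)C[C@H](O[Si](CC)(CC)CC)/C=C(\CBr)C(=O)OC | intermediate
27 | allylchromium dichloride from 26 (CrCl2 on C13 in place of bromine; not isolated) | O=C/C=C(\CO[Si](c1ccccc1)(c1ccccc1)C(C)(C)C)CC/C=C(/C)C[C@H](O[Si](CC)(CC)CC)/C=C(\C[Cr](Cl)Cl)C(=O)OC | intermediate
28 | dichlorochromium alkoxide of the ring-closed hydroxy ester (ten-membered ring, O6–Cr, C7 bearing 1-(methoxycarbonyl)ethenyl, 6,7-anti; not isolated) | Cl[Cr](Cl)O[C@@H]1/C=C(\CO[Si](c2ccccc2)(c2ccccc2)C(C)(C)C)CC/C=C(/C)C[C@H](O[Si](CC)(CC)CC)[C@H]1C(=C)C(=O)OC | intermediate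
29 | (3aS,4S,6Z,10Z,11aR)-10-{[tert-butyl(diphenyl)silyl]oxymethyl}-6-methyl-3-methylidene-4-(triethylsilyloxy)-3a,4,5,8,9,11a-hexahydrocyclodeca[b]furan-2(3H)-one | C=C1C(=O)O[C@@H]2/C=C(\CO[Si](c3ccccc3)(c3ccccc3)C(C)(C)C)CC/C=C(/C)C[C@H](O[Si](CC)(CC)CC)[C@@H]12 | intermediate
30 | (3aR,4S,6Z,10Z,11aR)-10-{[tert-butyl(diphenyl)silyl]oxymethyl}-4-hydroxy-6-methyl-3-methylidene-3a,4,5,8,9,11a-hexahydrocyclodeca[b]furan-2(3H)-one | C=C1C(=O)O[C@@H]2/C=C(\CO[Si](c3ccccc3)(c3ccccc3)C(C)(C)C)CC/C=C(/C)C[C@H](O)[C@@H]12 | intermediate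
31 | methyl (R)-3-hydroxy-2-methylpropanoate | COC(=O)[C@H](C)CO | starting material
32 | methyl (R)-3-{[tert-butyl(diphenyl)silyl]oxy}-2-methylpropanoate | COC(=O)[C@H](C)CO[Si](c1ccccc1)(c1ccccc1)C(C)(C)C | intermediate
33 | lithium (R)-3-{[tert-butyl(diphenyl)silyl]oxy}-2-methylpropanoate (not isolated) | [Li+].[O-]C(=O)[C@H](C)CO[Si](c1ccccc1)(c1ccccc1)C(C)(C)C | intermediate
34 | (R)-3-{[tert-butyl(diphenyl)silyl]oxy}-2-methylpropanoic acid | OC(=O)[C@H](C)CO[Si](c1ccccc1)(c1ccccc1)C(C)(C)C | intermediate
35 | O-acylisourea from 34 and DCC (not isolated) | O=C(OC(=NC1CCCCC1)NC1CCCCC1)[C@H](C)CO[Si](c1ccccc1)(c1ccccc1)C(C)(C)C | intermediate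
36 | (3aR,4S,6Z,10Z,11aR)-10-{[tert-butyl(diphenyl)silyl]oxymethyl}-6-methyl-3-methylidene-2-oxo-2,3,3a,4,5,8,9,11a-octahydrocyclodeca[b]furan-4-yl (2R)-3-{[tert-butyl(diphenyl)silyl]oxy}-2-methylpropanoate | C=C1C(=O)O[C@@H]2/C=C(\CO[Si](c3ccccc3)(c3ccccc3)C(C)(C)C)CC/C=C(/C)C[C@H](OC(=O)[C@H](C)CO[Si](c3ccccc3)(c3ccccc3)C(C)(C)C)[C@@H]12 | intermediate
37 | (3aR,4S,6Z,10Z,11aR)-10-(hydroxymethyl)-6-methyl-3-methylidene-2-oxo-2,3,3a,4,5,8,9,11a-octahydrocyclodeca[b]furan-4-yl (2R)-3-hydroxy-2-methylpropanoate | C=C1C(=O)O[C@@H]2/C=C(\CO)CC/C=C(/C)C[C@H](OC(=O)[C@H](C)CO)[C@@H]12 | target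

## Step count and least certain steps

Total: 21 steps. Longest linear sequence: 18 steps (1–7, 9–17, 20, 21) from diol 1; 16 steps counted from 5.

**Step 16 (key step).** The allylchromium may lose the C8 silyloxy group by vinylogous β-elimination. It may be protonated before it finds the aldehyde, or couple between molecules. The ring may close on the wrong face of C7 or with the syn C6/C7 relationship, and lactonisation may stall at the hydroxy ester. The fallback sets out from 22 and changes how the C7 nucleophile is made. Acetylation (Ac2O, pyridine, DMAP) would give Baylis–Hillman acetate F1. DDQ would free allylic alcohol F2, and MnO2 would give formyl acetate F3. Pd(PPh3)4 (zerovalent palladium, catalytic) with Et2Zn in THF at high dilution should ionise the acetate to a π-allylpalladium species and turn it into an allylzinc nucleophile. This adds to C6 through the same kind of closed transition state, and the zinc alkoxide lactonises. This palladium-catalysed umpolung allylation is known for allylic acetates, including medium-ring closures. The fallback returns to the route at 29.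

**Step 12.** Conversion of a hindered, lipophilic aldehyde may be slow. The long exposure to the amine may epimerise C8 or shift the silyl group, and the acrylate may oligomerise. The fallback sets out from 20. Methyl propiolate is hydroaluminated with i-Bu2AlH in the presence of N-methylmorpholine N-oxide to give vinylalane F4. This preformed α-acrylate anion equivalent should add to 20 at 0 °C without any amine and return to the route at 22.

**Step 7.** The iodo-ylide may form incompletely, leading to loss of iodine in the product, and Z selectivity may erode, giving geometric isomers that are hard to separate. The fallback sets out from 12. CBr4/PPh3 (first stage of the Corey–Fuchs reaction) would give dibromoalkene F5. A Negishi coupling that replaces only the bromine trans to the chain (Me2Zn, PdCl2(DPEphos) catalyst) would give (Z)-bromoalkene F6. Bromine–lithium exchange with t-BuLi generates the same alkenyllithium 16, so the fallback returns to the route at 17.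

**Step 11.** The oxidant may fail to discriminate between the two triethylsilyl ethers, attacking or cleaving at O8, and the amine may epimerise the α-silyloxy aldehyde. The fallback sets out from 18 and separates the two events. HF·pyridine buffered with pyridine in THF at −10 °C would remove only the primary silyl group to give primary alcohol F7. A Parikh–Doering oxidation (SO3·pyridine, DMSO, i-Pr2NEt) would then return to the route at 20.

## Further compounds

F1 | step 16 | Baylis–Hillman acetate: methyl (4S,6Z,10Z)-3-acetoxy-10-{[tert-butyl(diphenyl)silyl]oxymethyl}-12-[(4-methoxybenzyl)oxy]-6-methyl-2-methylidene-4-(triethylsilyloxy)dodeca-6,10-dienoate | COc1ccc(COC/C=C(\CO[Si](c2ccccc2)(c2ccccc2)C(C)(C)C)CC/C=C(/C)C[C@H](O[Si](CC)(CC)CC)C(OC(C)=O)C(=C)C(=O)OC)cc1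
F2 | step 16 | allylic alcohol: methyl (4S,6Z,10Z)-3-acetoxy-10-{[tert-butyl(diphenyl)silyl]oxymethyl}-12-hydroxy-6-methyl-2-methylidene-4-(triethylsilyloxy)dodeca-6,10-dienoate | OC/C=C(\CO[Si](c1ccccc1)(c1ccccc1)C(C)(C)C)CC/C=C(/C)C[C@H](O[Si](CC)(CC)CC)C(OC(C)=O)C(=C)C(=O)OC
F3 | step 16 | formyl acetate: methyl (4S,6Z,10Z)-3-acetoxy-10-{[tert-butyl(diphenyl)silyl]oxymethyl}-6-methyl-2-methylidene-12-oxo-4-(triethylsilyloxy)dodeca-6,10-dienoate | O=C/C=C(\CO[Si](c1ccccc1)(c1ccccc1)C(C)(C)C)CC/C=C(/C)C[C@H](O[Si](CC)(CC)CC)C(OC(C)=O)C(=C)C(=O)OC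
F4 | step 12 | vinylalane: methyl 2-(diisobutylalumanyl)prop-2-enoate | C=C(C(=O)OC)[Al](CC(C)C)CC(C)C
F5 | step 7 | dibromoalkene: (2Z)-7,7-dibromo-3-{[tert-butyl(diphenyl)silyl]oxymethyl}-1-[(4-methoxybenzyl)oxy]hepta-2,6-diene | COc1ccc(COC/C=C(\CO[Si](c2ccccc2)(c2ccccc2)C(C)(C)C)CCC=C(Br)Br)cc1
F6 | step 7 | (Z)-bromoalkene: (2Z,6Z)-7-bromo-3-{[tert-butyl(diphenyl)silyl]oxymethyl}-1-[(4-methoxybenzyl)oxy]octa-2,6-diene | COc1ccc(COC/C=C(\CO[Si](c2ccccc2)(c2ccccc2)C(C)(C)C)CC/C=C(/C)Br)cc1
F7 | step 11 | primary alcohol: (2S,4Z,8Z)-8-{[tert-butyl(diphenyl)silyl]oxymethyl}-10-[(4-methoxybenzyl)oxy]-4-methyl-2-(triethylsilyloxy)deca-4,8-dien-1-ol | COc1ccc(COC/C=C(\CO[Si](c2ccccc2)(c2ccccc2)C(C)(C)C)CC/C=C(/C)C[C@H](O[Si](CC)(CC)CC)CO)cc1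
A1 | alternative 1 | cis-decalin mesylate (C1 mesylate trans to the C10 methyl, C4 methyl ester, C6 4-methoxybenzyl ether, C7 3-[(4-methoxybenzyl)oxy]prop-1-en-2-yl, C8 triethylsilyl ether) | CS(=O)(=O)O[C@H]1CC[C@H](C(=O)OC)[C@H]2[C@@H](OCc3ccc(OC)cc3)[C@H](C(=C)COCc3ccc(OC)cc3)[C@@H](O[Si](CC)(CC)CC)C[C@@]12C
A2 | alternative 1 | cyclodecadiene C15 methyl ester | [C@@H]1(OCc2ccc(OC)cc2)/C=C(\C(=O)OC)CC/C=C(/C)C[C@H](O[Si](CC)(CC)CC)[C@H]1C(=C)COCc1ccc(OC)cc1
A3 | alternative 2 | redox-active ester: γ-lactone carrying the C4 alkenyl iodide and the N-(acyloxy)phthalimide beyond C3 | C1C(=O)O[C@H](/C=C(/I)CO[Si](c2ccccc2)(c2ccccc2)C(C)(C)C)[C@H]1[C@@H](O[Si](CC)(CC)CC)C/C(C)=C\CCC(=O)ON1C(=O)c2ccccc2C1=O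
A4 | alternative 2 | bicyclic lactone lacking the C13 methylene | C1C(=O)O[C@@H]2/C=C(\CO[Si](c3ccccc3)(c3ccccc3)C(C)(C)C)CC/C=C(/C)C[C@H](O[Si](CC)(CC)CC)[C@@H]12
A5 | alternative 3 | thirteen-membered α-(tributylstannyl) allyl ether (O8–C13 linked, C6 trans to C13 across C7=C11) | CCCC[Sn](CCCC)(CCCC)[C@@H]1OC/C(COCc2ccc(OC)cc2)=C/[C@H](OCc2ccc(OC)cc2)/C=C(\CO[Si](c2ccccc2)(c2ccccc2)C(C)(C)C)CC/C=C(/C)C1
A6 | alternative 3 | cyclodecadienol with free C8 hydroxyl | [C@@H]1(OCc2ccc(OC)cc2)/C=C(\CO[Si](c2ccccc2)(c2ccccc2)C(C)(C)C)CC/C=C(/C)C[C@H](O)[C@H]1C(=C)COCc1ccc(OC)cc1
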